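Ring A is built, not decorated. The hexasubstituted benzene is cut at C1–C2 and C5–C6 into a four-carbon cyclobutenone and a two-carbon siloxyalkyne. The cut exploits two features of ring A: C3–C4–C5 is a methyl enol ether flanked by two prenyl groups, and the C2 and C6 oxygens lie meta to each other on either side of the aroyl carbon C1. One neutral thermal operation (ring opening, ketene–alkyne [2+2], second opening, 6π closure) places all six substituents. Its precursors are 3-methoxy-2,4-diprenylcyclobutenone and a triisopropylsiloxyalkyne that carries ring B as a silylated benzhydrylic carbinol, which is oxidised to the ketone afterwards.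

Key step: step 7

Design notes
- **Graded silyl groups.** The carbinol oxygen carries triethylsilyl, the ring B phenol carries TBS, and the ynol oxygen carries TIPS. The carbinol can then be bared alone and oxidised while two of the three phenols are still masked.
- **No full desilylation before oxidation.** A 2,6-dihydroxy-4-methoxyphenyl 4-hydroxyphenyl carbinol loses water to quinone methides very easily. Free polyphenols are also attacked by MnO2.
- **Source of the siloxyalkyne.** It is made from a terminal alkyne by acetylide oxidation. An α-silyloxy arylacetic ester would be a poor source, because its benzylic α-hydrogen is removed by the amide bases and carbenoids that an ester-to-ynolate homologation needs.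
- **Silyl migration is harmless.** If the triethylsilyl group moves to the neighbouring C2 oxygen during the thermolysis, both isomers still converge on the target after oxidation and fluoride.

Assumption: 4-(tert-butyldimethylsilyloxy)benzaldehyde, ethynylmagnesium bromide (THF solution) and ethoxyacetylene (hexane solution) are bought. Every compound with the carbinol centre or the cyclobutenone C4 centre is racemic, and both centres vanish before the achiral target.

Step 1
Reactants: 1 ethoxyacetylene; 2 prenyl bromide
Product: 4 1-ethoxy-5-methylhex-4-en-1-yne, via lithium ethoxyacetylide 3 (not isolated)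
Conditions: n-BuLi (1.0 equiv), THF, −78 °C; DMPU, 2, −78 → 23 °C
Reagents that add atoms: none
Why: SN2 alkylation of a lithium alkoxyacetylide, activated by DMPU, at the unhindered primary carbon of the allylic bromide is standard acetylide alkylation and leaves the ynol ether untouched.

Step 2
Reactants: 4 1-ethoxy-5-methylhex-4-en-1-yne (two molecules)
Product: 6 rac-3-ethoxy-2,4-bis(3-methylbut-2-enyl)cyclobut-2-en-1-one, via prenylketene 5 (not isolated)
Conditions: PhCl (2 M), 120 °C, Ar, vented through a bubbler, stopped when 4 is consumed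
Reagents that add atoms: none
Why: This is the thermal dimerisation of a 1-ethoxyalkyne, in which retro-ene loss of ethene from one molecule gives aldoketene 5 and a second molecule traps it in a ketene–ynol ether [2+2] whose polarity (nucleophilic alkyne carbon to ketene carbonyl carbon) puts ethoxy at C3 and prenyl at C2 and C4, with C4 formed racemic.

Step 3
Reactants: 6 rac-3-ethoxy-2,4-bis(3-methylbut-2-enyl)cyclobut-2-en-1-one
Product: 7 rac-3-methoxy-2,4-bis(3-methylbut-2-enyl)cyclobut-2-en-1-one
Conditions: camphor-10-sulfonic acid (5 mol %), dry MeOH (0.1 M), 23 °C; Et3N quench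
Reagents that add atoms: methanol, CO
Why: Acid-catalysed transetherification of a vinylogous ester by addition–elimination at C3, the pathway by which 3-alkoxycyclobutenones are hydrolysed, is driven by methanol as solvent, and a trace of sulfonic acid at room temperature should not touch trisubstituted alkenes.

Step 4
Reactants: 8 4-(tert-butyldimethylsilyloxy)benzaldehyde; 9 ethynylmagnesium bromide
Product: 10 rac-1-[4-(tert-butyldimethylsilyloxy)phenyl]prop-2-yn-1-ol
Conditions: THF, 0 °C; aq NH4Cl
Reagents that add atoms: none
Why: Grignard 1,2-addition of an alkynyl nucleophile to a non-enolisable aromatic aldehyde gives a racemic carbinol centre, which is immaterial because it ends as the carbonyl carbon.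

Step 5
Reactants: 10 rac-1-[4-(tert-butyldimethylsilyloxy)phenyl]prop-2-yn-1-ol
Product: 11 rac-tert-butyldimethyl{4-[1-(triethylsilyloxy)prop-2-ynyl]phenoxy}silane
Conditions: Et3SiCl, imidazole, CH2Cl2, 0 → 23 °C
Reagents that add atoms: chlorotriethylsilane, CC[Si](Cl)(CC)CC
Why: This is standard imidazole-promoted silylation of a secondary alcohol, with triethylsilyl chosen because it can later be removed in the presence of the two aryl silyl ethers.

Step 6
Reactants: 11 rac-tert-butyldimethyl{4-[1-(triethylsilyloxy)prop-2-ynyl]phenoxy}silane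
Product: 14 rac-3-[4-(tert-butyldimethylsilyloxy)phenyl]-3-(triethylsilyloxy)-1-(triisopropylsilyloxy)prop-1-yne, via lithium acetylide 12 (not isolated), via lithium ynolate 13 (not isolated)
Conditions: n-BuLi (1.0 equiv), THF, −78 °C; t-BuOOLi [t-BuOOH in decane, LiN(SiMe3)2, THF, −78 °C], −78 → 0 °C; i-Pr3SiOTf, −78 → 0 °C; aqueous work-up, Et3N-deactivated silica
Reagents that add atoms: tert-butyl hydroperoxide (as its lithium salt, delivers the oxygen), CC(C)(C)OO; triisopropylsilyl trifluoromethanesulfonate, CC(C)[Si](OS(=O)(=O)C(F)(F)F)(C(C)C)C(C)C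
Why: Oxidation of a lithium acetylide by lithium tert-butyl peroxide (electrophilic oxygen transfer) gives the ynolate, and the bulky silyl triflate silylates it on oxygen rather than carbon, a known one-flask route from terminal alkynes to triisopropylsiloxyalkynes that needs one equivalent of strong base at the most acidic C–H only.

Step 7
Reactants: 7 rac-3-methoxy-2,4-bis(3-methylbut-2-enyl)cyclobut-2-en-1-one; 14 rac-3-[4-(tert-butyldimethylsilyloxy)phenyl]-3-(triethylsilyloxy)-1-(triisopropylsilyloxy)prop-1-yne
Product: 19 rac-2-{[4-(tert-butyldimethylsilyloxy)phenyl](triethylsilyloxy)methyl}-5-methoxy-4,6-bis(3-methylbut-2-enyl)-3-(triisopropylsilyloxy)phenol, via vinylketene 15 (not isolated), via alkenylcyclobutenone 16 (not isolated), via dienylketene 17 (not isolated), via cyclohexadienone 18 (not isolated)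
Conditions: 7 (1.3 equiv), 14 (1.0 equiv), PhMe (0.5 M), base-washed sealed tube, Ar, 110 °C then 135 °C
Reagents that add atoms: none
Why: Danheiser benzannulation, the known cascade of a cyclobutenone and a siloxyalkyne: conrotatory 4π opening of 7, with the C4 prenyl group turning outward, gives vinylketene 15, and its ketene C=C adds 14 in a [2+2] cycloaddition to give the 4-alkenylcyclobut-2-enone 16 (new bonds C1–C2 and C5–C6 of ring A). A second, reversible 4π opening cleaves the old carbonyl–alkene bond of the cyclobutenone and gives dienylketene 17, of which only the isomer with the enol ether arm turned inward can react on. Ring A closes by disrotatory 6π electrocyclisation between the ketene carbon (C2) and the enol ether terminus (C3), and 18 tautomerises to the phenol, which makes the sequence irreversible. No stereocentre of the target is set: the quaternary centre of 16 and the sp3 ring carbon of 18 are erased on aromatisation, and the carbinol centre is carried along racemic. The only selectivity needed is the orientation of the [2+2], and the silyloxy group secures it by making the alkyne carbon that bears the carbinol branch nucleophilic, so that it bonds to the electrophilic ketene carbonyl carbon while the oxygen-bearing carbon becomes C6. The medium is neutral and aprotic, so the prenyl groups, the new C2 phenol and the ionisable benzhydrylic silyl ether meet no acid; the donor methoxyl, which tames the ketene, is the main uncertainty and is met by high concentration and an excess of 7.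

Step 8
Reactants: 19 rac-2-{[4-(tert-butyldimethylsilyloxy)phenyl](triethylsilyloxy)methyl}-5-methoxy-4,6-bis(3-methylbut-2-enyl)-3-(triisopropylsilyloxy)phenol
Product: 20 rac-2-{[4-(tert-butyldimethylsilyloxy)phenyl](hydroxy)methyl}-5-methoxy-4,6-bis(3-methylbut-2-enyl)-3-(triisopropylsilyloxy)phenol
Conditions: HF·pyridine, pyridine, THF, 0 °C; aq NaHCO3; crude product taken on at once
Reagents that add atoms: none
Why: In this selective desilylation, acidic fluoride cleaves an alkyl triethylsilyl ether much faster than aryl TBS or TIPS ethers, and any ionisation of the benzhydrylic C–O bond is harmless because water returns the same racemic carbinol on work-up.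

Step 9
Reactants: 20 rac-2-{[4-(tert-butyldimethylsilyloxy)phenyl](hydroxy)methyl}-5-methoxy-4,6-bis(3-methylbut-2-enyl)-3-(triisopropylsilyloxy)phenol
Product: 21 [4-(tert-butyldimethylsilyloxy)phenyl][2-hydroxy-4-methoxy-3,5-bis(3-methylbut-2-enyl)-6-(triisopropylsilyloxy)phenyl]methanone
Conditions: activated MnO2 (20 equiv), CH2Cl2, 23 °C
Reagents that add atoms: none
Why: MnO2 oxidation of a doubly benzylic alcohol, well known for o-hydroxybenzyl alcohols, is neutral, spares prenyl groups and silyl ethers, and gives a ketone whose hydrogen bond to the C2 hydroxyl shields that phenol from further oxidation.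

Step 10
Reactants: 21 [4-(tert-butyldimethylsilyloxy)phenyl][2-hydroxy-4-methoxy-3,5-bis(3-methylbut-2-enyl)-6-(triisopropylsilyloxy)phenyl]methanone
Product: 22 Vismiaphenone D, [2,6-dihydroxy-4-methoxy-3,5-bis(3-methylbut-2-enyl)phenyl](4-hydroxyphenyl)methanone
Conditions: Bu4NF (2.5 equiv), AcOH (2.5 equiv), THF, 0 °C
Reagents that add atoms: none
Why: Fluoride-mediated cleavage of aryl silyl ethers is fast when the phenol is ortho or para to a carbonyl group, and the acetic acid buffer keeps the product phenolates from air oxidation.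

Compound list
1 | ethoxyacetylene | CCOC#C | starting material
2 | prenyl bromide (1-bromo-3-methylbut-2-ene) | CC(C)=CCBr | starting material
3 | lithium ethoxyacetylide | CCOC#C[Li] | intermediate
4 | 1-ethoxy-5-methylhex-4-en-1-yne | CCOC#CCC=C(C)C | intermediate
5 | prenylketene (5-methylhexa-1,4-dien-1-one) | O=C=CCC=C(C)C | intermediate
6 | rac-3-ethoxy-2,4-bis(3-methylbut-2-enyl)cyclobut-2-en-1-one | O=C1C(CC=C(C)C)=C(OCC)C1CC=C(C)C | intermediate
7 | rac-3-methoxy-2,4-bis(3-methylbut-2-enyl)cyclobut-2-en-1-one | O=C1C(CC=C(C)C)=C(OC)C1CC=C(C)C | intermediate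
8 | 4-(tert-butyldimethylsilyloxy)benzaldehyde | O=Cc1ccc(O[Si](C)(C)C(C)(C)C)cc1 | starting material
9 | ethynylmagnesium bromide | C#C[Mg]Br | starting material
10 | rac-1-[4-(tert-butyldimethylsilyloxy)phenyl]prop-2-yn-1-ol | C#CC(O)c1ccc(O[Si](C)(C)C(C)(C)C)cc1 | intermediate
11 | rac-tert-butyldimethyl{4-[1-(triethylsilyloxy)prop-2-ynyl]phenoxy}silane | C#CC(O[Si](CC)(CC)CC)c1ccc(O[Si](C)(C)C(C)(C)C)cc1 | intermediate
12 | lithium acetylide of 11 | [Li]C#CC(O[Si](CC)(CC)CC)c1ccc(O[Si](C)(C)C(C)(C)C)cc1 | intermediate
13 | lithium ynolate, lithium 3-[4-(tert-butyldimethylsilyloxy)phenyl]-3-(triethylsilyloxy)prop-1-yn-1-olate | [Li]OC#CC(O[Si](CC)(CC)CC)c1ccc(O[Si](C)(C)C(C)(C)C)cc1 | intermediate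
14 | rac-3-[4-(tert-butyldimethylsilyloxy)phenyl]-3-(triethylsilyloxy)-1-(triisopropylsilyloxy)prop-1-yne | CC(C)[Si](OC#CC(O[Si](CC)(CC)CC)c1ccc(O[Si](C)(C)C(C)(C)C)cc1)(C(C)C)C(C)C | intermediate
15 | vinylketene, (3Z)-3-methoxy-7-methyl-2-(3-methylbut-2-enyl)octa-1,3,6-trien-1-one (prenyl CH2 trans to the ketene-bearing carbon) | O=C=C(CC=C(C)C)/C(OC)=C/CC=C(C)C | intermediate
16 | 4-alkenylcyclobut-2-enone, 2-{[4-(tert-butyldimethylsilyloxy)phenyl](triethylsilyloxy)methyl}-4-(1-methoxy-5-methylhexa-1,4-dienyl)-4-(3-methylbut-2-enyl)-3-(triisopropylsilyloxy)cyclobut-2-en-1-one, racemic diastereomer mixture | O=C1C(C(O[Si](CC)(CC)CC)c2ccc(O[Si](C)(C)C(C)(C)C)cc2)=C(O[Si](C(C)C)(C(C)C)C(C)C)C1(CC=C(C)C)/C(OC)=C/CC=C(C)C | intermediate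
17 | dienylketene from 16 (central alkene with the ketene-bearing carbon and the enol ether arm cis) | O=C=C(C(O[Si](CC)(CC)CC)c1ccc(O[Si](C)(C)C(C)(C)C)cc1)/C(O[Si](C(C)C)(C(C)C)C(C)C)=C(CC=C(C)C)\C(OC)=C\CC=C(C)C | intermediate
18 | cyclohexa-2,4-dienone tautomer of 19 (sp3 carbon at ring A C3), racemic diastereomer mixture | O=C1C(C(O[Si](CC)(CC)CC)c2ccc(O[Si](C)(C)C(C)(C)C)cc2)=C(O[Si](C(C)C)(C(C)C)C(C)C)C(CC=C(C)C)=C(OC)C1CC=C(C)C | intermediate
19 | rac-2-{[4-(tert-butyldimethylsilyloxy)phenyl](triethylsilyloxy)methyl}-5-methoxy-4,6-bis(3-methylbut-2-enyl)-3-(triisopropylsilyloxy)phenol | COc1c(CC=C(C)C)c(O)c(C(O[Si](CC)(CC)CC)c2ccc(O[Si](C)(C)C(C)(C)C)cc2)c(O[Si](C(C)C)(C(C)C)C(C)C)c1CC=C(C)C | intermediate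
20 | rac-2-{[4-(tert-butyldimethylsilyloxy)phenyl](hydroxy)methyl}-5-methoxy-4,6-bis(3-methylbut-2-enyl)-3-(triisopropylsilyloxy)phenol | COc1c(CC=C(C)C)c(O)c(C(O)c2ccc(O[Si](C)(C)C(C)(C)C)cc2)c(O[Si](C(C)C)(C(C)C)C(C)C)c1CC=C(C)C | intermediate
21 | [4-(tert-butyldimethylsilyloxy)phenyl][2-hydroxy-4-methoxy-3,5-bis(3-methylbut-2-enyl)-6-(triisopropylsilyloxy)phenyl]methanone | COc1c(CC=C(C)C)c(O)c(C(=O)c2ccc(O[Si](C)(C)C(C)(C)C)cc2)c(O[Si](C(C)C)(C(C)C)C(C)C)c1CC=C(C)C | intermediate
22 | Vismiaphenone D | COc1c(CC=C(C)C)c(O)c(C(=O)c2ccc(O)cc2)c(O)c1CC=C(C)C | target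

Total step count: 10. Longest linear sequence: 7 (steps 1–3 or steps 4–6, then steps 7–10).

Steps most likely to fail

1. **Step 7.**
   - What may go wrong: the methoxyl donor lowers the electrophilicity of the ketene and the nucleophilic alkyne carbon is hindered. The [2+2] may therefore be outrun by reclosure of the vinylketene, by thermal loss of silanol from the benzhydrylic ether next to the newly formed phenol, or by acylation of that phenol by the vinylketene.
   - Fallback: it gives up the ring construction for classical phloroglucinol chemistry. It sets out from prenyl bromide 2 and rejoins at target 22. Phloroglucinol is acylated with 4-hydroxybenzoic acid (ZnCl2, POCl3, 65 °C, Friedel–Crafts acylation) to 2,4,4',6-tetrahydroxybenzophenone F1. Double C-prenylation with 2 (aq KOH, 0 °C) should give 2,4,4',6-tetrahydroxy-3,5-bis(3-methylbut-2-enyl)benzophenone F2. Over- and under-alkylation are the price of this step. One equivalent of t-BuMe2SiCl with imidazole silylates the only hydroxyl that is neither chelated nor flanked by prenyl groups, giving the 4'-silyl ether F3. Me3SiCHN2 in PhMe/MeOH then methylates the one remaining non-chelated hydroxyl at C4 to give the 4-O-methyl 4'-silyl ether F4. Bu4NF/AcOH gives 22.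

2. **Step 6.**
   - What may go wrong: oxygen transfer to an acetylide made less nucleophilic by the propargylic oxygen may be slow. The ynolate may expel silanolate on warming. The acid-sensitive siloxyalkyne may decompose on silica.
   - Fallback: it reaches the ynolate without an oxidant. It sets out from aldehyde 8 and rejoins at ynolate 13, and so at 14. The lithium enolate of ethyl dibromoacetate (LiN(SiMe3)2, THF, −78 °C) is added to 8 in an aldol reaction to give ethyl 2,2-dibromo-3-[4-(tert-butyldimethylsilyloxy)phenyl]-3-hydroxypropanoate F5. Et3SiOTf with 2,6-lutidine gives its triethylsilyl ether F6. t-BuLi (4 equiv, THF, −78 → 0 °C) carries out two bromine–lithium exchanges, and the ester dianion expels lithium ethoxide to give 13. This is trapped with i-Pr3SiOTf as in the main route.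

3. **Step 3.**
   - What may go wrong: the exchange is an equilibrium and may stall at the stage of methanol addition. The acid may slowly add methanol to the prenyl alkenes. The strained ring may be cleaved by solvolysis.
   - Fallback: it replaces the equilibrium by dealkylation and irreversible O-methylation. It sets out from 6 and rejoins at 7. LiOH in THF/H2O (0 → 23 °C) saponifies the vinylogous ester to a stabilised enolate salt. Cold citric acid (pH 3) then liberates 3-hydroxy-2,4-bis(3-methylbut-2-enyl)cyclobut-2-en-1-one F7. Me3SiCHN2 in PhMe/MeOH at 0 °C methylates on oxygen. The two enol oxygens are equivalent by symmetry, so only 7 can result.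

Further compounds
F1 | step 7 | 2,4,4',6-tetrahydroxybenzophenone | O=C(c1ccc(O)cc1)c1c(O)cc(O)cc1O
F2 | step 7 | 2,4,4',6-tetrahydroxy-3,5-bis(3-methylbut-2-enyl)benzophenone | O=C(c1ccc(O)cc1)c1c(O)c(CC=C(C)C)c(O)c(CC=C(C)C)c1O
F3 | step 7 | [4-(tert-butyldimethylsilyloxy)phenyl][2,4,6-trihydroxy-3,5-bis(3-methylbut-2-enyl)phenyl]methanone | O=C(c1ccc(O[Si](C)(C)C(C)(C)C)cc1)c1c(O)c(CC=C(C)C)c(O)c(CC=C(C)C)c1O
F4 | step 7 | [4-(tert-butyldimethylsilyloxy)phenyl][2,6-dihydroxy-4-methoxy-3,5-bis(3-methylbut-2-enyl)phenyl]methanone | COc1c(CC=C(C)C)c(O)c(C(=O)c2ccc(O[Si](C)(C)C(C)(C)C)cc2)c(O)c1CC=C(C)C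
F5 | step 6 | rac-ethyl 2,2-dibromo-3-[4-(tert-butyldimethylsilyloxy)phenyl]-3-hydroxypropanoate | CCOC(=O)C(Br)(Br)C(O)c1ccc(O[Si](C)(C)C(C)(C)C)cc1
F6 | step 6 | rac-ethyl 2,2-dibromo-3-[4-(tert-butyldimethylsilyloxy)phenyl]-3-(triethylsilyloxy)propanoate | CCOC(=O)C(Br)(Br)C(O[Si](CC)(CC)CC)c1ccc(O[Si](C)(C)C(C)(C)C)cc1
F7 | step 3 | rac-3-hydroxy-2,4-bis(3-methylbut-2-enyl)cyclobut-2-en-1-one | O=C1C(CC=C(C)C)=C(O)C1CC=C(C)C
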